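**Remark (assumption):** 3-methoxy-2-methylphenol (1) is taken as a purchasable compound. Compound 18 is drawn with the geometry of the expected major isomer; the geometry does not matter because both double bonds are hydrogenated in step 8.

## Structural features

The target (C30H42O8) consists of two identical 2-hydroxy-5-methoxy-6-methyl-1,4-benzoquinone rings joined only through an unbranched tetradecane-1,14-diyl chain (C1'–C14') attached at ring carbon C3 of each ring; there is no ring fusion and no stereocentre, so no stereochemical relationship has to be set. Each ring is fully substituted, numbered here C1(=O), C2(OH), C3(chain), C4(=O), C5(OMe), C6(Me), so that the four oxygens stand 1,2,4,5 and the free hydroxyl O2 is para to the methyl ether O5. The hydroxyquinone is a vinylogous carboxylic acid and a redox-active Michael acceptor that would not survive ylides, organolithiums or strong bases, and must therefore be carried as a protected arene and unveiled last. The saturated chain is inert and symmetrical, and its only handles are the two benzylic termini C1' and C14'. The real difficulty is twofold: four oxygens must be placed on each ring with only O5 methylated, and a C–C bond must be made at a ring carbon (C3) flanked on both sides by oxygen substituents (O2 and O4). The key step exploits the fact that C1' and C14' are benzylic carbons on C3: each can enter as the formyl carbon of a fully oxygenated benzaldehyde, and the remaining C2'–C13' unit is a symmetrical twelve-carbon piece that can carry an ylide carbon at each end. Because only O5 is a methyl ether, the triol set free at the end has a single para pair of free hydroxyls (O1/O4), so that oxidation can lead only to the required hydroxy-methoxy-quinone.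

## Logic of the disconnections

**20 ⇒ 19 ⇒ 18.** No skeletal bond is cut. Backwards, both quinones are reduced to the level of 19, the six hydroxyls (O1, O2, O4 of each ring) are capped through O–CH2Ph bonds, and C1'=C2' and C13'=C14' are reintroduced. The reason is that the sensitive functionality then appears only in the last operation. The gain is that the two alkenes and the six benzyl ethers are removed by one and the same reagent. The demand is complete hydrogenolysis at six hindered ethers without touching the O5–CH3 bond, followed by an oxidation that stops at the quinone.

**18 ⇒ 2 × 13 + 17.** The bonds cut are C1'=C2' and C13'=C14'. Cutting there puts the electrophilic carbon on the ring, where it is easy to install, and leaves a symmetrical C12 nucleophile. The gain is three components of low complexity, two of them identical. The demand is complete olefination at both termini of 17, each terminus consuming one molecule of 13, whose carbonyl group sits between two benzyloxy groups.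

**17 ⇒ 16 ⇒ 14 + 2 × 15.** The two C–P bonds are cut. Both pieces are catalogue compounds and 16 is a stable, storable salt. The forward step only has to be driven to double quaternisation, and the salt must be dry before deprotonation.

**13 ⇒ 12 ⇒ 10 ⇒ 8.** The C3–C1' bond is cut, with 11 as the one-carbon source, and then the C3–Br bond, with 9 as the bromine source. C3 is the only unsubstituted ring position of 8, so no regiochemical question arises. The demand is that halogen–metal exchange in 10 outruns deprotonation of the OCH2Ph groups.

**8 ⇒ 7 ⇒ 5.** Three O–CH2Ph bonds (from 6) and, behind them, three O–acetyl bonds are cut. This exchanges the acetates, which would not survive an organolithium or an ylide, for ethers that do and that leave under hydrogen. The demand is that the air-sensitive 7 is never exposed to oxygen under basic conditions.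

**5 ⇒ 3.** The C2–O2 bond is cut, the acetyl groups coming from 4. This reduces the tetra-oxygenated ring to a simple quinone. The demand is regiochemical: oxygen must enter at C2 (para to the methoxy group), not at C3.

**3 ⇒ 1.** The C4–O4 bond is cut, the oxygen coming from 2. Compound 1 already holds O1, O5 with its methyl group, and the C6 methyl in the correct relationship. The forward oxidation must attack the position para to the free hydroxyl, which is the only para position available.

## Other disconnections considered

Alternative 1: The rings themselves are cut, each at C3–C4 and C5–C6. C1–C3 with the chain then come from an enone, C6 with its methyl from the ethyl group of that ketone, and C4/C5 from a malonate. In the forward key step the bis(enone) A2 and two equivalents of dimethyl malonate A3 with NaOMe would undergo Michael addition at each β-carbon, Dieckmann closure, saponification and decarboxylation to give the bis(cyclohexanedione) A1; aromatisation would then give the bis(resorcinol) A4. In its favour are cheap acyclic materials, no protecting groups up to A4, and no phosphine oxide. The chain is in place before the ring exists, so no bond has to be made at a hindered aromatic carbon. On raw-material cost and on avoiding organolithium chemistry this plan is the better one. Against it, A1 carries only two of the four ring oxygens (O1 and O5), related by a local mirror plane. Each ring of A4 would need a statistical mono-O-methylation, done on two rings at once, and then two further oxidations (phenol to quinone for O4, quinone acetoxylation for O2) before the final saponification and oxidation. In comparison, the annulation is mechanistically sound, but it settles none of the features that make the target hard. The oxygenation chemistry that the chosen plan runs once on a small monomer would be run twice over on a lipophilic dimer. On step economy it is worse: about three steps to A2, then annulation, aromatisation and four or five two-directional steps, against eight in all.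

Alternative 2: Each arene is cut at C2–C3 and C4–C5 into an alkyne unit (C3 with the chain, C4 with its oxygen) and a four-carbon cyclobutenone unit (C5, C6, C1, C2); the C1–C2 bond is re-formed in the ring closure. In the forward key step, heating the bis(siloxyalkyne) A6 with two equivalents of the racemic cyclobutenone A7 would give the bis(phenol) A5. The sequence is 4π opening to a vinylketene, regioselective [2+2] addition to the ynol ether, a second 4π opening, 6π electrocyclisation and tautomerisation. In its favour, the hexasubstituted ring would be assembled with all four oxygens in place and already differentiated (free OH at O2, silyl ethers at O1 and O4, methyl ether at O5). The regiochemistry follows from the polarity of ketene and ynol ether, not from directing effects. After the key step only fluoride desilylation to 19 and air oxidation to 20 remain. On regiochemical certainty and on brevity of the endgame (no benzyl groups, no hydrogenation) this alternative is the better plan. On step economy the two plans are roughly equal: about four steps would be needed for A7 and about two for A6, followed by the annulation and two more steps. Against it, A6 is a hydrolytically and thermally sensitive bis-ynol ether. The ketene intermediates may dimerise or acylate the product phenol at the temperature required. Four pericyclic events must run cleanly at both ends of one molecule, so mono-annulated material still bearing a siloxyalkyne is to be expected, and the free phenol between silyl ethers invites silyl migration. In comparison, the chosen plan uses ordinary reagents, stable intermediates and a textbook key step, and is preferred on robustness.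

Alternative 3: The chain is cut at C3'=C4' and C11'=C12' of a diene precursor. The eight-carbon middle (C4'–C11') comes from cis-cyclooctene A10, and two three-carbon arms are already attached to the arene in the arylbutene A9. In the forward key step, second-generation Grubbs catalyst would open A10 and cap both ends with A9 to give the diene A8. By atom balance one molecule of ethene A11 is released per molecule of A8, since the ring opening expels nothing and only the pair of capping events liberates a C2 fragment. In its favour are catalytic, neutral conditions that leave benzyl ethers alone, and no stoichiometric phosphorus waste. The reacting alkenes lie three carbons from the crowded ring, so steric hindrance at the reacting centres is lower than at the doubly ortho-substituted carbonyl group of 13. On these points it is the better plan. The endgame is the same hydrogenation–oxidation, so it is equal there. Against it stands selectivity. A9 would homodimerise, A10 would undergo ring-opening polymerisation, and products containing two or more C8 units would form beside A8. After hydrogenation those homologues differ from 20 only in chain length and would be hard to remove, whereas the Wittig union can deliver only the chain length defined by 16. Suppressing oligomers would require a large excess of A9, the costly component. In comparison, A9 itself needs a C–C bond to the hindered ring carbon (homoallylation of 12, or allylation of 13 and deoxygenation), so the difficult bond is moved, not avoided. The step count is about the same and nominally one lower (four steps to 10, one to A9, metathesis, one-step endgame). The chosen plan is preferred for fidelity of chain length.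

Key step: step 7

## Route

Step 1
Reactants: 1 3-methoxy-2-methylphenol; 2 dipotassium nitrosodisulfonate (Fremy's salt)
Product: 3 2-methoxy-3-methylcyclohexa-2,5-diene-1,4-dione
Conditions: (KO3S)2NO (2.2 equiv), KH2PO4, H2O–acetone, 0 °C to rt
Reagents that add atoms: dipotassium nitrosodisulfonate 2, [K+].[K+].[O]N(S(=O)(=O)[O-])S(=O)(=O)[O-]
Why: Teuber oxidation: the nitroxyl radical abstracts the phenolic hydrogen and a second equivalent couples at the only carbon para to the hydroxyl (C4), so elimination of imidodisulfonate can give only the 1,4-quinone carrying OMe and Me on the same double bond.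

Step 2
Reactants: 3 2-methoxy-3-methylcyclohexa-2,5-diene-1,4-dione; 4 acetic anhydride
Product: 5 5-methoxy-6-methylbenzene-1,2,4-triyl triacetate
Conditions: Ac2O (solvent), H2SO4 (cat.), 0 °C to rt
Reagents that add atoms: acetic anhydride 4, CC(=O)OC(C)=O
Why: Thiele–Winter acetoxylation: the unit MeO–C5=C6–C1=O is a vinylogous ester and stays intact, so acid-promoted 1,4-addition should run across O=C4–C3=C2 with acetate entering at C2, para to the methoxy group (the orientation known for methoxy-1,4-benzoquinone), overriding the weaker C6-methyl donor; enolisation and acetylation then give the triacetate.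

Step 3
Reactants: 5 5-methoxy-6-methylbenzene-1,2,4-triyl triacetate; 6 benzyl bromide
Product: 8 1,2,5-tris(benzyloxy)-4-methoxy-3-methylbenzene, via free triol 7 (not isolated)
Conditions: AcCl (cat.), MeOH, Ar, 50 °C; evaporate; BnBr (3.6 equiv), K2CO3, DMF, Ar, 60 °C
Reagents that add atoms: benzyl bromide 6, BrCc1ccccc1
Why: Acid-catalysed transesterification frees the triol in a medium in which it is not autoxidised, and Williamson etherification of the three phenoxides under argon in a dipolar aprotic solvent (favouring O- over C-alkylation) caps O1, O2 and O4; the aryl methyl ether is inert.

Step 4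
Reactants: 8 1,2,5-tris(benzyloxy)-4-methoxy-3-methylbenzene; 9 N-bromosuccinimide
Product: 10 1,2,4-tris(benzyloxy)-3-bromo-5-methoxy-6-methylbenzene
Conditions: NBS (1.05 equiv), MeCN, 0 °C to rt, dark
Reagents that add atoms: N-bromosuccinimide 9, O=C1CCC(=O)N1Br
Why: Electrophilic aromatic bromination at the single ring C–H (C3), which lies ortho to two benzyloxy groups on a tetra-alkoxy ring far more electron-rich than the benzyl phenyl rings; polar, dark, anhydrous conditions suppress radical benzylic bromination and oxidative dealkylation.

Step 5
Reactants: 10 1,2,4-tris(benzyloxy)-3-bromo-5-methoxy-6-methylbenzene; 11 N,N-dimethylformamide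
Product: 13 2,3,6-tris(benzyloxy)-5-methoxy-4-methylbenzaldehyde, via aryllithium 12 (not isolated)
Conditions: n-BuLi (1.05 equiv), THF, −78 °C; DMF, −78 °C to 0 °C; 1 M HCl
Reagents that add atoms: N,N-dimethylformamide 11, CN(C)C=O
Why: Bromine–lithium exchange at −78 °C is faster than deprotonation of the OCH2Ph groups and gives an aryllithium stabilised by two flanking oxygens; Bouveault formylation with DMF stops at the lithium hemiaminal, which cannot over-add and releases the aldehyde on acidic work-up.

Step 6
Reactants: 14 1,12-dibromododecane; 15 triphenylphosphine
Product: 16 dodecane-1,12-diylbis(triphenylphosphonium) dibromide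
Conditions: PPh3 (2.2 equiv), MeCN, reflux; Et2O trituration; dry in vacuo
Reagents that add atoms: triphenylphosphine 15, c1ccc(cc1)P(c1ccccc1)c1ccccc1
Why: Twofold SN2 quaternisation of the phosphine by an unhindered primary dibromide; the bis-salt separates from the monosalt and excess phosphine by its insolubility in ether.

Step 7
Reactants: 16 dodecane-1,12-diylbis(triphenylphosphonium) dibromide; 13 2,3,6-tris(benzyloxy)-5-methoxy-4-methylbenzaldehyde
Product: 18 (1Z,13Z)-1,14-bis[2,3,6-tris(benzyloxy)-5-methoxy-4-methylphenyl]tetradeca-1,13-diene, via bis-ylide 17 (not isolated)
Conditions: NaN(SiMe3)2 (2.0 equiv), THF, 0 °C to rt; then 13 (2.2 equiv, of which two molecules are incorporated per molecule of 16), −78 °C to rt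
Reagents that add atoms: 2,3,6-tris(benzyloxy)-5-methoxy-4-methylbenzaldehyde 13, O=Cc1c(OCc2ccccc2)c(OCc2ccccc2)c(C)c(OC)c1OCc1ccccc1
Why: Two equivalents of NaN(SiMe3)2 remove one proton next to each phosphorus of 16 and give the non-stabilised bis-ylide 17. Each of its two ylide carbons (C2', C13') then adds to the formyl carbon of one molecule of 13 (the future C1' and C14'), so that two molecules of 13 are built into 18 and both aryl-bearing ends of the product derive from the same aldehyde. The addition is a [2+2] union that gives a cis-oxaphosphetane under these lithium-free conditions, and syn-cycloreversion releases the Z-alkene and triphenylphosphine oxide, whose strong P=O bond drives the step. The closest known reaction type is the Wittig olefination of aromatic aldehydes with alkylidenetriphenylphosphoranes, including two-directional versions with α,ω-bis-ylides. No ring is closed and no stereocentre is created; the alkene geometry needs no control because step 8 saturates both double bonds. The selectivity the step does need is complete olefination at both termini: 13 has no α-hydrogen and cannot quench the ylide by proton transfer, a non-stabilised ylide is reactive enough for a carbonyl group flanked by two benzyloxy groups, and the slight excess of 13 carries the mono-olefinated ylide on to 18. The base is held at two equivalents so that no free amide remains to attack the carbonyl group, and the benzyl and methyl ethers are inert to ylide and amide alike.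

Step 8
Reactants: 18 (1Z,13Z)-1,14-bis[2,3,6-tris(benzyloxy)-5-methoxy-4-methylphenyl]tetradeca-1,13-diene
Product: 20 3,3'-(tetradecane-1,14-diyl)bis(2-hydroxy-5-methoxy-6-methylcyclohexa-2,5-diene-1,4-dione), via bis(triol) 19 (not isolated)
Conditions: H2 (1 atm), Pd/C (10%), EtOAc–MeOH, rt; filter; air, rt
Reagents that add atoms: none
Why: Heterogeneous hydrogenation saturates both styrenyl double bonds and hydrogenolyses the six benzylic C–O bonds while the ring and the aryl methyl ether are inert; the hydroxyhydroquinone rings of 19 are then autoxidised across their only para pair of free hydroxyls (O1/O4) to the 2-hydroxy-1,4-quinone, the methyl group on O5 excluding any other quinone.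

## Compound list

1 | 3-methoxy-2-methylphenol | COc1cccc(O)c1C | starting material
2 | dipotassium nitrosodisulfonate (Fremy's salt) | [K+].[K+].[O]N(S(=O)(=O)[O-])S(=O)(=O)[O-] | starting material
3 | 2-methoxy-3-methylcyclohexa-2,5-diene-1,4-dione | COC1=C(C)C(=O)C=CC1=O | intermediate
4 | acetic anhydride | CC(=O)OC(C)=O | starting material
5 | 5-methoxy-6-methylbenzene-1,2,4-triyl triacetate | COc1c(C)c(OC(C)=O)c(OC(C)=O)cc1OC(C)=O | intermediate
6 | benzyl bromide | BrCc1ccccc1 | starting material
7 | 5-methoxy-6-methylbenzene-1,2,4-triol | COc1c(C)c(O)c(O)cc1O | intermediate
8 | 1,2,5-tris(benzyloxy)-4-methoxy-3-methylbenzene | COc1c(C)c(OCc2ccccc2)c(OCc2ccccc2)cc1OCc1ccccc1 | intermediate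
9 | N-bromosuccinimide | O=C1CCC(=O)N1Br | starting material
10 | 1,2,4-tris(benzyloxy)-3-bromo-5-methoxy-6-methylbenzene | COc1c(C)c(OCc2ccccc2)c(OCc2ccccc2)c(Br)c1OCc1ccccc1 | intermediate
11 | N,N-dimethylformamide | CN(C)C=O | starting material
12 | [2,3,6-tris(benzyloxy)-5-methoxy-4-methylphenyl]lithium | COc1c(C)c(OCc2ccccc2)c(OCc2ccccc2)c([Li])c1OCc1ccccc1 | intermediate
13 | 2,3,6-tris(benzyloxy)-5-methoxy-4-methylbenzaldehyde | O=Cc1c(OCc2ccccc2)c(OCc2ccccc2)c(C)c(OC)c1OCc1ccccc1 | intermediate
14 | 1,12-dibromododecane | BrCCCCCCCCCCCCBr | starting material
15 | triphenylphosphine | c1ccc(cc1)P(c1ccccc1)c1ccccc1 | starting material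
16 | dodecane-1,12-diylbis(triphenylphosphonium) dibromide | [Br-].[Br-].c1ccccc1[P+](c1ccccc1)(c1ccccc1)CCCCCCCCCCCC[P+](c1ccccc1)(c1ccccc1)c1ccccc1 | intermediate
17 | dodecane-1,12-diylidenebis(triphenylphosphorane) | c1ccccc1P(c1ccccc1)(c1ccccc1)=CCCCCCCCCCCC=P(c1ccccc1)(c1ccccc1)c1ccccc1 | intermediate
18 | (1Z,13Z)-1,14-bis[2,3,6-tris(benzyloxy)-5-methoxy-4-methylphenyl]tetradeca-1,13-diene | COc1c(C)c(OCc2ccccc2)c(OCc2ccccc2)c(/C=C\CCCCCCCCCC/C=C\c2c(OCc3ccccc3)c(OCc3ccccc3)c(C)c(OC)c2OCc2ccccc2)c1OCc1ccccc1 | intermediate
19 | 3,3'-(tetradecane-1,14-diyl)bis(5-methoxy-6-methylbenzene-1,2,4-triol) | COc1c(C)c(O)c(O)c(CCCCCCCCCCCCCCc2c(O)c(O)c(C)c(OC)c2O)c1O | intermediate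
20 | 3,3'-(tetradecane-1,14-diyl)bis(2-hydroxy-5-methoxy-6-methylcyclohexa-2,5-diene-1,4-dione) | COC1=C(C)C(=O)C(O)=C(CCCCCCCCCCCCCCC2=C(O)C(=O)C(C)=C(OC)C2=O)C1=O | target

## Step count and least certain steps

Total step count: 8. Longest linear sequence: 7 steps (steps 1, 2, 3, 4, 5, 7, 8); step 6 is a one-step branch.

**Step 7 (key step).** The most likely failure is stalling after the first olefination. The sparingly soluble salt 16 may be deprotonated incompletely, or the second ylide terminus may be protonated by adventitious moisture before it reaches the hindered carbonyl group, leaving mono-olefinated phosphonium material. The fallback gives up olefination and makes the two C3–C1' bonds as sp2–sp3 bonds. It sets out from 10, which is converted by direct magnesium insertion (Mg turnings, LiCl, THF) into [2,3,6-tris(benzyloxy)-5-methoxy-4-methylphenyl]magnesium bromide F1; no alkyl halide is formed in this way that could compete in the coupling. Two equivalents of F1 are coupled with commercial 1,14-dibromotetradecane F2 under Li2CuCl4 catalysis (Kochi-type Grignard–alkyl halide coupling) to give 1,14-bis[2,3,6-tris(benzyloxy)-5-methoxy-4-methylphenyl]tetradecane F3. Hydrogenolysis of F3 under the conditions of step 8 brings the material back to the route at 19.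

**Step 2.** The risk is addition of acetate at the other unsubstituted quinone carbon (C3, favoured by the methyl donor), or acid-induced degradation, so that the fourth oxygen ends up meta to the methoxy group. The fallback fixes the pattern by electrophilic substitution governed by two ether oxygens. It sets out from 1, which is O-benzylated with 6 and K2CO3 to 1-(benzyloxy)-3-methoxy-2-methylbenzene F4. Dibromination with 9 (2.1 equiv) at the two positions ortho/para to both ethers gives 1-(benzyloxy)-4,6-dibromo-3-methoxy-2-methylbenzene F5. Twofold palladium-catalysed hydroxylation (Pd2(dba)3, tBuXPhos, KOH, dioxane–H2O, 100 °C) gives 4-(benzyloxy)-6-methoxy-5-methylbenzene-1,3-diol F6, and O-benzylation with 6 returns to the route at 8.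

**Step 3.** The risk is oxidation of the transient triol 7 or its phenoxides by traces of oxygen once base is added, followed by incomplete O-benzylation or C-benzylation at C3. The fallback accepts the oxidation and passes through the air-stable quinone level. It sets out from 5, which is saponified in air (K2CO3, MeOH, air; then acid) to 5-hydroxy-2-methoxy-3-methylcyclohexa-2,5-diene-1,4-dione F7, a compound that can be purified at leisure. Reductive benzylation under phase-transfer conditions (Na2S2O4, 6, KOH, Bu4NBr, THF–H2O), in which dithionite keeps regenerating 7 until all three oxygens are etherified, returns to the route at 8.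

**Step 5.** The risk is proton transfer from an ortho OCH2Ph group to the aryllithium 12 (anion translocation followed by [1,2]-Wittig rearrangement), or simple protonation back to 8. The fallback avoids the organometallic altogether and sets out from 8. Rieche formylation with dichloromethyl methyl ether and AgOTf (AgO3SCF3) in CH2Cl2 at −78 °C gives 1,2,4-tris(benzyloxy)-3-[chloro(methoxy)methyl]-5-methoxy-6-methylbenzene F8, which is hydrolysed on aqueous work-up and so returns to the route at 13, bypassing 10 and 12.

**Step 8.** The risk is an uncontrolled autoxidation: the hydrogen peroxide produced may attack the electron-rich rings or the hydroxyquinone, or the oxidation may stop part-way at quinhydrone-type mixtures. Slow hydrogenolysis of the most hindered ethers is a further risk. The fallback isolates a protected, air-stable derivative and uses a defined oxidant. It sets out from crude 19, which is acetylated under argon (Ac2O, pyridine, DMAP) to 3,3'-(tetradecane-1,14-diyl)bis(5-methoxy-6-methylbenzene-1,2,4-triyl) hexaacetate F9 and purified. Methanolysis (K2CO3, MeOH, Ar) followed by aqueous FeCl3 then returns to the route at 20.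

## Further compounds

F1 | step 7 | [2,3,6-tris(benzyloxy)-5-methoxy-4-methylphenyl]magnesium bromide | COc1c(C)c(OCc2ccccc2)c(OCc2ccccc2)c([Mg]Br)c1OCc1ccccc1
F2 | step 7 | 1,14-dibromotetradecane | BrCCCCCCCCCCCCCCBr
F3 | step 7 | 1,14-bis[2,3,6-tris(benzyloxy)-5-methoxy-4-methylphenyl]tetradecane | COc1c(C)c(OCc2ccccc2)c(OCc2ccccc2)c(CCCCCCCCCCCCCCc2c(OCc3ccccc3)c(OCc3ccccc3)c(C)c(OC)c2OCc2ccccc2)c1OCc1ccccc1
F4 | step 2 | 1-(benzyloxy)-3-methoxy-2-methylbenzene | COc1cccc(OCc2ccccc2)c1C
F5 | step 2 | 1-(benzyloxy)-4,6-dibromo-3-methoxy-2-methylbenzene | COc1c(C)c(OCc2ccccc2)c(Br)cc1Br
F6 | step 2 | 4-(benzyloxy)-6-methoxy-5-methylbenzene-1,3-diol | COc1c(C)c(OCc2ccccc2)c(O)cc1O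
F7 | step 3 | 5-hydroxy-2-methoxy-3-methylcyclohexa-2,5-diene-1,4-dione | COC1=C(C)C(=O)C(O)=CC1=O
F8 | step 5 | 1,2,4-tris(benzyloxy)-3-[chloro(methoxy)methyl]-5-methoxy-6-methylbenzene (racemic) | COC(Cl)c1c(OCc2ccccc2)c(OCc2ccccc2)c(C)c(OC)c1OCc1ccccc1
F9 | step 8 | 3,3'-(tetradecane-1,14-diyl)bis(5-methoxy-6-methylbenzene-1,2,4-triyl) hexaacetate | COc1c(C)c(OC(C)=O)c(OC(C)=O)c(CCCCCCCCCCCCCCc2c(OC(C)=O)c(OC(C)=O)c(C)c(OC)c2OC(C)=O)c1OC(C)=O
A1 | alternative 1 | 5,5'-(tetradecane-1,14-diyl)bis(3-hydroxy-2-methylcyclohex-2-en-1-one) | CC1=C(O)CC(CCCCCCCCCCCCCCC2CC(O)=C(C)C(=O)C2)CC1=O
A2 | alternative 1 | (4E,20E)-tetracosa-4,20-diene-3,22-dione | CCC(=O)/C=C/CCCCCCCCCCCCCC/C=C/C(=O)CC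
A3 | alternative 1 | dimethyl malonate | COC(=O)CC(=O)OC
A4 | alternative 1 | 5,5'-(tetradecane-1,14-diyl)bis(2-methylbenzene-1,3-diol) | Cc1c(O)cc(CCCCCCCCCCCCCCc2cc(O)c(C)c(O)c2)cc1O
A5 | alternative 2 | 2,2'-(tetradecane-1,14-diyl)bis[6-(tert-butyldimethylsilyloxy)-4-methoxy-5-methyl-3-(triisopropylsilyloxy)phenol] | COc1c(C)c(O[Si](C)(C)C(C)(C)C)c(O)c(CCCCCCCCCCCCCCc2c(O)c(O[Si](C)(C)C(C)(C)C)c(C)c(OC)c2O[Si](C(C)C)(C(C)C)C(C)C)c1O[Si](C(C)C)(C(C)C)C(C)C
A6 | alternative 2 | 1,18-bis(triisopropylsilyloxy)octadeca-1,17-diyne | CC(C)[Si](C(C)C)(C(C)C)OC#CCCCCCCCCCCCCCCC#CO[Si](C(C)C)(C(C)C)C(C)C
A7 | alternative 2 | 4-(tert-butyldimethylsilyloxy)-2-methoxy-3-methylcyclobut-2-en-1-one (racemic) | COC1=C(C)C(O[Si](C)(C)C(C)(C)C)C1=O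
A8 | alternative 3 | (3E,11E)-1,14-bis[2,3,6-tris(benzyloxy)-5-methoxy-4-methylphenyl]tetradeca-3,11-diene | COc1c(C)c(OCc2ccccc2)c(OCc2ccccc2)c(CC/C=C/CCCCCC/C=C/CCc2c(OCc3ccccc3)c(OCc3ccccc3)c(C)c(OC)c2OCc2ccccc2)c1OCc1ccccc1
A9 | alternative 3 | 1,2,4-tris(benzyloxy)-3-(but-3-en-1-yl)-5-methoxy-6-methylbenzene | C=CCCc1c(OCc2ccccc2)c(OCc2ccccc2)c(C)c(OC)c1OCc1ccccc1
A10 | alternative 3 | (Z)-cyclooctene | C1CCC/C=C\CC1
A11 | alternative 3 | ethene | C=C
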